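The benzotropolone core is numbered as a benzo[7]annulene (benzenoid C1–C4, fusion C4a and C9a, C5 carbonyl, C6 hydroxyl, C7–C9; chroman G with the gallate on C1, chroman F on C8). The route disconnects the benzenoid ring at C4a–C9a and C1–C2: C4a, C4, C3 and C2 map onto a 3-acyl-4,5-bis(benzyloxy)-2-pyrone and C9a–C1 onto an alkyne ending in chroman G. One intramolecular pyrone–alkyne Diels–Alder reaction with loss of CO2 builds the benzene ring and the seven-membered ring together. In the precursor the tether runs from the pyrone through the C5 ketone, C6H2 and a C7=C8 alkene bearing chroman F, with C6 and C9 cis (E by the sequence rules).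

Key step: step 17

Remark: ChF stands for the (2R,3R)-3,5,7-tris(benzyloxy)chroman-2-yl group and ChG for the (2R,3R)-5,7-bis(benzyloxy)-3-{[3,4,5-tris(benzyloxy)benzoyl]oxy}chroman-2-yl group; both chromans have the same configuration and are drawn from one enantiopure 2-ethynylchroman-3-ol, and 3,5-bis(benzyloxy)phenol and 3,4,5-tris(benzyloxy)benzoic acid are assumed to be bought in benzylated form.

Step 1
Reactants: 1 acrolein; 2 ethynyltrimethylsilane
Product: 3 rac-5-(trimethylsilyl)pent-1-en-4-yn-3-ol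
Conditions: 2, n-BuLi, THF, −78 °C; then 1, −78 °C
Reagents that add atoms: none
Why: 1,2-addition of a lithium acetylide to an enal (carbonyl alkynylation) should give the racemic vinyl alkynyl carbinol, whose centre is resolved in step 2.

Step 2
Reactants: 3 rac-5-(trimethylsilyl)pent-1-en-4-yn-3-ol
Product: 4 (1S)-1-[(2R)-oxiran-2-yl]-3-(trimethylsilyl)prop-2-yn-1-ol
Conditions: Ti(OiPr)4 (0.2 equiv), L-(+)-diisopropyl tartrate (0.24 equiv), tBuOOH (0.6 equiv), 4 Å molecular sieves, CH2Cl2, −20 °C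
Reagents that add atoms: tert-butyl hydroperoxide, CC(C)(C)OO
Why: Sharpless asymmetric epoxidation run as a kinetic resolution: with the L-(+)-tartrate the (R)-enantiomer of 3 should be epoxidised fast on its vinyl group to the erythro epoxy alcohol, so the reagent sets the oxirane centre (R) and the resolution selects the carbinol centre (S), while the alkyne is inert and unreacted (S)-3 is separated.

Step 3
Reactants: 4 (1S)-1-[(2R)-oxiran-2-yl]-3-(trimethylsilyl)prop-2-yn-1-ol; 5 3,5-bis(benzyloxy)phenol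
Product: 6 (2R)-2-[(1R)-1-[3,5-bis(benzyloxy)phenoxy]-3-(trimethylsilyl)prop-2-yn-1-yl]oxirane
Conditions: PPh3, DIAD, THF, 0 °C → rt
Reagents that add atoms: none
Why: Mitsunobu etherification of the secondary propargylic alcohol by the phenol should proceed with clean inversion (S carbinol to R aryl ether), the epoxide is untouched and the bulky silyl group disfavours attack at the alkyne terminus.

Step 4
Reactants: 6 (2R)-2-[(1R)-1-[3,5-bis(benzyloxy)phenoxy]-3-(trimethylsilyl)prop-2-yn-1-yl]oxirane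
Product: 7 (2R,3R)-5,7-bis(benzyloxy)-2-[(trimethylsilyl)ethynyl]chroman-3-ol
Conditions: (CF3)2CHOH, 0 °C → rt
Reagents that add atoms: none
Why: intramolecular Friedel–Crafts epoxide–arene alkylation promoted by the hydrogen-bonding solvent: the ring carbon ortho to the ether oxygen should open the oxirane at its terminal CH2 (6-endo closure to the 3-chromanol), so C2 (from the ether carbon) and C3 (from the oxirane carbon) are not touched and the 2,3-cis relation follows from steps 2 and 3; gold catalysts are avoided because they would activate the aryl propargyl ether.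

Step 5
Reactants: 7 (2R,3R)-5,7-bis(benzyloxy)-2-[(trimethylsilyl)ethynyl]chroman-3-ol
Product: 8 (2R,3R)-5,7-bis(benzyloxy)-2-ethynylchroman-3-ol
Conditions: K2CO3 (0.2 equiv), MeOH, rt
Reagents that add atoms: none
Why: methoxide-mediated protodesilylation of the alkynylsilane should free the terminal alkyne without touching either stereocentre.

Step 6
Reactants: 8 (2R,3R)-5,7-bis(benzyloxy)-2-ethynylchroman-3-ol
Product: 9 (2R,3R)-3,5,7-tris(benzyloxy)-2-ethynylchromane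
Conditions: NaH (1.1 equiv), BnBr, Bu4NI (cat.), THF/DMF, 0 °C
Reagents that add atoms: benzyl bromide, BrCc1ccccc1
Why: Williamson etherification should be selective because the alkoxide forms far more readily than the acetylide.

Step 7
Reactants: 9 (2R,3R)-3,5,7-tris(benzyloxy)-2-ethynylchromane; 10 but-3-en-1-ol
Product: 11 but-3-en-1-yl 2-ChF-prop-2-enoate
Conditions: CO (30 bar), Pd(OAc)2 (2 mol %), 2-(diphenylphosphino)pyridine (30 mol %), MeSO3H (10 mol %), 10 (5 equiv), N-methylpyrrolidone, 50 °C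
Reagents that add atoms: carbon monoxide, [C-]#[O+]
Why: palladium-catalysed Markovnikov hydroalkoxycarbonylation of a terminal alkyne with the pyridylphosphine system should give the branched 2-substituted acrylate and places the future C9 carbon on C8, while the alkene of 10 is not carbonylated.

Step 8
Reactants: 11 but-3-en-1-yl 2-ChF-prop-2-enoate
Product: 12 3-ChF-5,6-dihydro-2H-pyran-2-one
Conditions: second-generation Hoveyda–Grubbs catalyst (5 mol %), toluene, 80 °C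
Reagents that add atoms: none
Why: ring-closing metathesis of the acrylate with the homoallyl ester should give the six-membered unsaturated lactone, whose ring forces C6 and C9 to be cis on the new trisubstituted C7=C8 bond; the phosphine-free catalyst avoids conjugate addition to the acrylate.

Step 9
Reactants: 12 3-ChF-5,6-dihydro-2H-pyran-2-one
Product: 13 (2E)-2-ChF-pent-2-ene-1,5-diol
Conditions: iBu2AlH (4 equiv), CH2Cl2, −78 → 0 °C
Reagents that add atoms: none
Why: 1,2-reduction of the unsaturated lactone by the aluminium hydride should give the diol with the alkene geometry of the ring retained (hydroxymethyl and hydroxyethyl cis).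

Step 10
Reactants: 13 (2E)-2-ChF-pent-2-ene-1,5-diol
Product: 14 (3Z)-5-chloro-4-ChF-pent-3-en-1-ol
Conditions: N-chlorosuccinimide, Me2S, CH2Cl2, −20 → 0 °C
Reagents that add atoms: N-chlorosuccinimide, O=C1CCC(=O)N1Cl
Why: Corey–Kim halogenation: only the allylic alkoxysulfonium ion should be displaced by chloride, whereas the saturated primary one reverts to the alcohol on work-up, under neutral conditions.

Step 11
Reactants: 8 (2R,3R)-5,7-bis(benzyloxy)-2-ethynylchroman-3-ol; 15 3,4,5-tris(benzyloxy)benzoic acid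
Product: 16 (2R,3R)-5,7-bis(benzyloxy)-2-ethynylchroman-3-yl 3,4,5-tris(benzyloxy)benzoate
Conditions: DCC, DMAP, CH2Cl2, rt
Reagents that add atoms: none
Why: Steglich esterification acylates the secondary alcohol with retention at C3.

Step 12
Reactants: 14 (3Z)-5-chloro-4-ChF-pent-3-en-1-ol; 16 (2R,3R)-5,7-bis(benzyloxy)-2-ethynylchroman-3-yl 3,4,5-tris(benzyloxy)benzoate
Product: 18 (3E)-7-ChG-4-ChF-hept-3-en-6-yn-1-ol, via allylic iodide 17 (not isolated)
Conditions: CuI (1.0 equiv), NaI (1.0 equiv), K2CO3, DMF, rt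
Reagents that add atoms: none
Why: copper-mediated coupling of a terminal alkyne with an allylic halide (iodide formed in the flask by halide exchange) should substitute at the primary carbon to give the skipped enyne and forms the C9–C9a bond; the ester and the free hydroxyl are tolerated.

Step 13
Reactants: 18 (3E)-7-ChG-4-ChF-hept-3-en-6-yn-1-ol
Product: 20 (3E)-7-ChG-4-ChF-hept-3-en-6-ynoic acid, via aldehyde 19 (not isolated)
Conditions: TEMPO (0.2 equiv), PhI(OAc)2 (2.2 equiv), CH2Cl2/H2O, rt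
Reagents that add atoms: water, O
Why: oxoammonium-catalysed oxidation of the primary alcohol through the aldehyde hydrate to the acid runs near neutrality, so the β,γ-double bond should stay in place.

Step 14
Reactants: 21 ethyl 4-(benzyloxy)-3-oxobutanoate
Product: 23 5-(benzyloxy)-4-hydroxy-2H-pyran-2-one, via formyl keto ester 22 (not isolated)
Conditions: NaH, THF, 0 °C; n-BuLi, −78 °C; HCO2Et, −78 → 0 °C; 1 M HCl; then TsOH (cat.), toluene, 80 °C
Reagents that add atoms: ethyl formate, CCOC=O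
Why: Claisen-type formylation of the β-keto ester dianion at its γ-carbon followed by lactonisation of the enol oxygen onto the ester should give the 4-hydroxy-2-pyrone.

Step 15
Reactants: 20 (3E)-7-ChG-4-ChF-hept-3-en-6-ynoic acid; 23 5-(benzyloxy)-4-hydroxy-2H-pyran-2-one
Product: 25 5-(benzyloxy)-4-hydroxy-3-[(3E)-7-ChG-4-ChF-hept-3-en-6-ynoyl]-2H-pyran-2-one, via enol ester 24 (not isolated)
Conditions: DCC, DMAP (1.2 equiv), CH2Cl2, rt → 40 °C
Reagents that add atoms: none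
Why: O-acylation of the hydroxypyrone followed by DMAP-mediated O-to-C acyl migration (Fries-type) is the standard entry to 3-acyl-4-hydroxy-2-pyrones and forms the C4a–C5 bond.

Step 16
Reactants: 25 5-(benzyloxy)-4-hydroxy-3-[(3E)-7-ChG-4-ChF-hept-3-en-6-ynoyl]-2H-pyran-2-one
Product: 26 4,5-bis(benzyloxy)-3-[(3E)-7-ChG-4-ChF-hept-3-en-6-ynoyl]-2H-pyran-2-one
Conditions: BnOH, PPh3, DIAD, THF, 0 °C
Reagents that add atoms: benzyl alcohol, OCc1ccccc1
Why: Mitsunobu alkylation of the acidic vinylogous acid at the 4-oxygen needs no base, so the β,γ-unsaturated ketone should not be enolised or moved into conjugation.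

Step 17
Reactants: 26 4,5-bis(benzyloxy)-3-[(3E)-7-ChG-4-ChF-hept-3-en-6-ynoyl]-2H-pyran-2-one
Product: 28 3,4-bis(benzyloxy)-1-ChG-8-ChF-6,9-dihydro-5H-benzo[7]annulen-5-one, via bridged lactone 27 (not isolated)
Conditions: o-C6H4Cl2 (0.005 M, degassed), BHT (0.1 equiv), 160 °C, sealed tube
Reagents that add atoms: none
Why: The pyrone acts as the diene (its C3 and C6, the future C4a and C2) in a thermal type 1 intramolecular [4+2] cycloaddition across the tethered alkyne, which forms C4a–C9a and C1–C2 and gives the 2-oxabicyclo[2.2.2]octadienone 27; retro-[4+2] loss of CO2 then aromatises the new ring and makes the sequence irreversible. The closest known reaction type is the intramolecular 2-pyrone–alkyne Diels–Alder benzannulation with CO2 extrusion, documented mainly for tethers that close five- and six-membered rings. The benzene ring closes by cycloaddition followed by cycloreversion, and the seven-membered ring closes through the five-atom tether C5–C9 when C4a bonds to C9a. No stereocentre is formed, since the bridgeheads of 27 vanish on aromatisation and the four chroman centres are remote. Regiochemistry is fixed by the tether, and the alkyne rather than the C7=C8 alkene reacts because that alkene lies only two atoms from the pyrone and cannot span both diene termini. The sp2 ketone at C5, which also lowers the diene LUMO, and the cis placement of C6 and C9 on the alkene remove rotors and hold the alkyne over the diene.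

Step 18
Reactants: 28 3,4-bis(benzyloxy)-1-ChG-8-ChF-6,9-dihydro-5H-benzo[7]annulen-5-one
Product: 30 3,4-bis(benzyloxy)-6-hydroxy-1-ChG-8-ChF-6,9-dihydro-5H-benzo[7]annulen-5-one (both C6 epimers), via sodium dienolate 29 (not isolated)
Conditions: NaN(SiMe3)2, THF, −78 °C, 10 min; then 3-phenyl-2-(phenylsulfonyl)oxaziridine, −78 °C
Reagents that add atoms: 3-phenyl-2-(phenylsulfonyl)oxaziridine, O=S(=O)(c1ccccc1)N1OC1c1ccccc1
Why: enolate hydroxylation with an N-sulfonyloxaziridine: the doubly activated C6 methylene is deprotonated and the dienolate should be oxygenated at its α-carbon C6 (the γ-carbon C8 is fully substituted), at low temperature and short enolate lifetime to keep the aryloxy group on chroman F in place; the new C6 centre is removed in step 19.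

Step 19
Reactants: 30 3,4-bis(benzyloxy)-6-hydroxy-1-ChG-8-ChF-6,9-dihydro-5H-benzo[7]annulen-5-one
Product: 32 3,4-bis(benzyloxy)-6-hydroxy-1-ChG-8-ChF-5H-benzo[7]annulen-5-one, via 5,6-dione 31 (not isolated)
Conditions: Dess–Martin periodinane, CH2Cl2, 0 °C → rt
Reagents that add atoms: none
Why: oxidation of the α-ketol gives the 5,6-dione, which should tautomerise through C9–H to the aromatic tropolone; any double-bond isomer of 28 or 30 would converge on the same product.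

Step 20
Reactants: 32 3,4-bis(benzyloxy)-6-hydroxy-1-ChG-8-ChF-5H-benzo[7]annulen-5-one
Product: 33 theaflavin-3-gallate
Conditions: H2 (1 atm), Pd(OH)2/C, THF/MeOH, rt
Reagents that add atoms: none
Why: hydrogenolysis should remove all ten benzyl ethers while the cyclic C2–O bonds of the chromans, the gallate ester and the tropolone survive as in flavan-3-ol chemistry; no stereocentre is touched.

Compound list
1 | acrolein | C=CC=O | starting material
2 | ethynyltrimethylsilane | C#C[Si](C)(C)C | starting material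
3 | rac-5-(trimethylsilyl)pent-1-en-4-yn-3-ol | C=CC(O)C#C[Si](C)(C)C | intermediate
4 | (1S)-1-[(2R)-oxiran-2-yl]-3-(trimethylsilyl)prop-2-yn-1-ol | C[Si](C)(C)C#C[C@H](O)[C@H]1CO1 | intermediate
5 | 3,5-bis(benzyloxy)phenol | Oc1cc(OCc2ccccc2)cc(OCc2ccccc2)c1 | starting material
6 | (2R)-2-[(1R)-1-[3,5-bis(benzyloxy)phenoxy]-3-(trimethylsilyl)prop-2-yn-1-yl]oxirane | C[Si](C)(C)C#C[C@@H](Oc1cc(OCc2ccccc2)cc(OCc2ccccc2)c1)[C@H]1CO1 | intermediate
7 | (2R,3R)-5,7-bis(benzyloxy)-2-[(trimethylsilyl)ethynyl]chroman-3-ol | C[Si](C)(C)C#C[C@H]1Oc2cc(OCc3ccccc3)cc(OCc3ccccc3)c2C[C@H]1O | intermediate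
8 | (2R,3R)-5,7-bis(benzyloxy)-2-ethynylchroman-3-ol | C#C[C@H]1Oc2cc(OCc3ccccc3)cc(OCc3ccccc3)c2C[C@H]1O | intermediate
9 | (2R,3R)-3,5,7-tris(benzyloxy)-2-ethynylchromane | C#C[C@H]1Oc2cc(OCc3ccccc3)cc(OCc3ccccc3)c2C[C@H]1OCc1ccccc1 | intermediate
10 | but-3-en-1-ol | C=CCCO | starting material
11 | but-3-en-1-yl 2-ChF-prop-2-enoate | C=CCCOC(=O)C(=C)[C@H]1Oc2cc(OCc3ccccc3)cc(OCc3ccccc3)c2C[C@H]1OCc1ccccc1 | intermediate
12 | 3-ChF-5,6-dihydro-2H-pyran-2-one | O=C1OCCC=C1[C@H]1Oc2cc(OCc3ccccc3)cc(OCc3ccccc3)c2C[C@H]1OCc1ccccc1 | intermediate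
13 | (2E)-2-ChF-pent-2-ene-1,5-diol | OC/C(=C\CCO)[C@H]1Oc2cc(OCc3ccccc3)cc(OCc3ccccc3)c2C[C@H]1OCc1ccccc1 | intermediate
14 | (3Z)-5-chloro-4-ChF-pent-3-en-1-ol | ClC/C(=C\CCO)[C@H]1Oc2cc(OCc3ccccc3)cc(OCc3ccccc3)c2C[C@H]1OCc1ccccc1 | intermediate
15 | 3,4,5-tris(benzyloxy)benzoic acid | OC(=O)c1cc(OCc2ccccc2)c(OCc2ccccc2)c(OCc2ccccc2)c1 | starting material
16 | (2R,3R)-5,7-bis(benzyloxy)-2-ethynylchroman-3-yl 3,4,5-tris(benzyloxy)benzoate | C#C[C@H]1Oc2cc(OCc3ccccc3)cc(OCc3ccccc3)c2C[C@H]1OC(=O)c1cc(OCc2ccccc2)c(OCc2ccccc2)c(OCc2ccccc2)c1 | intermediate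
17 | (3Z)-5-iodo-4-ChF-pent-3-en-1-ol | IC/C(=C\CCO)[C@H]1Oc2cc(OCc3ccccc3)cc(OCc3ccccc3)c2C[C@H]1OCc1ccccc1 | intermediate
18 | (3E)-7-ChG-4-ChF-hept-3-en-6-yn-1-ol | OCC/C=C([C@H]1Oc2cc(OCc3ccccc3)cc(OCc3ccccc3)c2C[C@H]1OCc1ccccc1)\CC#C[C@H]1Oc2cc(OCc3ccccc3)cc(OCc3ccccc3)c2C[C@H]1OC(=O)c1cc(OCc2ccccc2)c(OCc2ccccc2)c(OCc2ccccc2)c1 | intermediate
19 | (3E)-7-ChG-4-ChF-hept-3-en-6-ynal | O=CC/C=C([C@H]1Oc2cc(OCc3ccccc3)cc(OCc3ccccc3)c2C[C@H]1OCc1ccccc1)\CC#C[C@H]1Oc2cc(OCc3ccccc3)cc(OCc3ccccc3)c2C[C@H]1OC(=O)c1cc(OCc2ccccc2)c(OCc2ccccc2)c(OCc2ccccc2)c1 | intermediate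
20 | (3E)-7-ChG-4-ChF-hept-3-en-6-ynoic acid | OC(=O)C/C=C([C@H]1Oc2cc(OCc3ccccc3)cc(OCc3ccccc3)c2C[C@H]1OCc1ccccc1)\CC#C[C@H]1Oc2cc(OCc3ccccc3)cc(OCc3ccccc3)c2C[C@H]1OC(=O)c1cc(OCc2ccccc2)c(OCc2ccccc2)c(OCc2ccccc2)c1 | intermediate
21 | ethyl 4-(benzyloxy)-3-oxobutanoate | CCOC(=O)CC(=O)COCc1ccccc1 | starting material
22 | ethyl 4-(benzyloxy)-3,5-dioxopentanoate (racemic formyl tautomer) | CCOC(=O)CC(=O)C(OCc1ccccc1)C=O | intermediate
23 | 5-(benzyloxy)-4-hydroxy-2H-pyran-2-one | O=C1C=C(O)C(OCc2ccccc2)=CO1 | intermediate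
24 | 5-(benzyloxy)-2-oxo-2H-pyran-4-yl (3E)-7-ChG-4-ChF-hept-3-en-6-ynoate | O=C4C=C(OC(=O)C/C=C([C@H]1Oc2cc(OCc3ccccc3)cc(OCc3ccccc3)c2C[C@H]1OCc1ccccc1)\CC#C[C@H]1Oc2cc(OCc3ccccc3)cc(OCc3ccccc3)c2C[C@H]1OC(=O)c1cc(OCc2ccccc2)c(OCc2ccccc2)c(OCc2ccccc2)c1)C(OCc5ccccc5)=CO4 | intermediate
25 | 5-(benzyloxy)-4-hydroxy-3-[(3E)-7-ChG-4-ChF-hept-3-en-6-ynoyl]-2H-pyran-2-one | O=C4OC=C(OCc5ccccc5)C(O)=C4C(=O)C/C=C([C@H]1Oc2cc(OCc3ccccc3)cc(OCc3ccccc3)c2C[C@H]1OCc1ccccc1)\CC#C[C@H]1Oc2cc(OCc3ccccc3)cc(OCc3ccccc3)c2C[C@H]1OC(=O)c1cc(OCc2ccccc2)c(OCc2ccccc2)c(OCc2ccccc2)c1 | intermediate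
26 | 4,5-bis(benzyloxy)-3-[(3E)-7-ChG-4-ChF-hept-3-en-6-ynoyl]-2H-pyran-2-one | O=C4OC=C(OCc5ccccc5)C(OCc5ccccc5)=C4C(=O)C/C=C([C@H]1Oc2cc(OCc3ccccc3)cc(OCc3ccccc3)c2C[C@H]1OCc1ccccc1)\CC#C[C@H]1Oc2cc(OCc3ccccc3)cc(OCc3ccccc3)c2C[C@H]1OC(=O)c1cc(OCc2ccccc2)c(OCc2ccccc2)c(OCc2ccccc2)c1 | intermediate
27 | bridged 2-oxabicyclo[2.2.2]octa-5,7-dien-3-one cycloadduct of 26 (both bridgehead diastereomers) | O=C4OC5C(OCc6ccccc6)=C(OCc6ccccc6)C47C(=O)C/C=C([C@H]1Oc2cc(OCc3ccccc3)cc(OCc3ccccc3)c2C[C@H]1OCc1ccccc1)\CC7=C5[C@H]1Oc2cc(OCc3ccccc3)cc(OCc3ccccc3)c2C[C@H]1OC(=O)c1cc(OCc2ccccc2)c(OCc2ccccc2)c(OCc2ccccc2)c1 | intermediate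
28 | 3,4-bis(benzyloxy)-1-ChG-8-ChF-6,9-dihydro-5H-benzo[7]annulen-5-one | O=C4CC=C([C@H]1Oc2cc(OCc3ccccc3)cc(OCc3ccccc3)c2C[C@H]1OCc1ccccc1)Cc5c([C@H]1Oc2cc(OCc3ccccc3)cc(OCc3ccccc3)c2C[C@H]1OC(=O)c1cc(OCc2ccccc2)c(OCc2ccccc2)c(OCc2ccccc2)c1)cc(OCc6ccccc6)c(OCc6ccccc6)c54 | intermediate
29 | sodium dienolate of 28 | [Na+].[O-]C4=CC=C([C@H]1Oc2cc(OCc3ccccc3)cc(OCc3ccccc3)c2C[C@H]1OCc1ccccc1)Cc5c([C@H]1Oc2cc(OCc3ccccc3)cc(OCc3ccccc3)c2C[C@H]1OC(=O)c1cc(OCc2ccccc2)c(OCc2ccccc2)c(OCc2ccccc2)c1)cc(OCc6ccccc6)c(OCc6ccccc6)c54 | intermediate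
30 | 3,4-bis(benzyloxy)-6-hydroxy-1-ChG-8-ChF-6,9-dihydro-5H-benzo[7]annulen-5-one (C6 epimers) | O=C4C(O)C=C([C@H]1Oc2cc(OCc3ccccc3)cc(OCc3ccccc3)c2C[C@H]1OCc1ccccc1)Cc5c([C@H]1Oc2cc(OCc3ccccc3)cc(OCc3ccccc3)c2C[C@H]1OC(=O)c1cc(OCc2ccccc2)c(OCc2ccccc2)c(OCc2ccccc2)c1)cc(OCc6ccccc6)c(OCc6ccccc6)c54 | intermediate
31 | 3,4-bis(benzyloxy)-1-ChG-8-ChF-5H-benzo[7]annulene-5,6(9H)-dione | O=C4C(=O)C=C([C@H]1Oc2cc(OCc3ccccc3)cc(OCc3ccccc3)c2C[C@H]1OCc1ccccc1)Cc5c([C@H]1Oc2cc(OCc3ccccc3)cc(OCc3ccccc3)c2C[C@H]1OC(=O)c1cc(OCc2ccccc2)c(OCc2ccccc2)c(OCc2ccccc2)c1)cc(OCc6ccccc6)c(OCc6ccccc6)c54 | intermediate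
32 | 3,4-bis(benzyloxy)-6-hydroxy-1-ChG-8-ChF-5H-benzo[7]annulen-5-one (deca-O-benzyl theaflavin-3-gallate) | O=C4C(O)=CC([C@H]1Oc2cc(OCc3ccccc3)cc(OCc3ccccc3)c2C[C@H]1OCc1ccccc1)=Cc5c([C@H]1Oc2cc(OCc3ccccc3)cc(OCc3ccccc3)c2C[C@H]1OC(=O)c1cc(OCc2ccccc2)c(OCc2ccccc2)c(OCc2ccccc2)c1)cc(OCc6ccccc6)c(OCc6ccccc6)c54 | intermediate
33 | theaflavin-3-gallate | O=C(O[C@@H]1Cc2c(O)cc(O)cc2O[C@@H]1c1cc(O)c(O)c2c(=O)c(O)cc([C@H]3Oc4cc(O)cc(O)c4C[C@H]3O)cc12)c1cc(O)c(O)c(O)c1 | target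

Total step count: 20. Longest linear sequence: 18 steps (steps 1–10, 12, 13, 15–20).

Steps most likely to fail

Step 17. The cycloaddition through a seven-membered tether may be slower than thermal migration of the C7=C8 double bond into conjugation with the ketone or than decomposition of the benzyl ethers, so the pyrone may be consumed without ring closure. The fallback sets out from 25 and changes the activation of the diene: BF3·OEt2 and iPr2NEt in CH2Cl2 should convert the 3-acyl-4-hydroxypyrone into its difluoroboron chelate F1, in which the dioxaborine ring lowers the pyrone LUMO and holds the acyl group coplanar. Thermolysis in toluene should then give, after loss of CO2, the chelated ortho-hydroxyaryl ketone F2. Hydrolysis of the chelate (NaOAc, aqueous EtOH, 60 °C) frees the 4-hydroxy benzannulenone F3, and Mitsunobu benzylation (BnOH, PPh3, DIAD) comes back to the route at 28.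

Step 18. The dienolate may expel the aryloxy group of chroman F in a vinylogous elimination, or may be oxygenated at the wrong terminus. The fallback sets out from 28 and works through the enol under acidic conditions: nitrosation with tBuONO and Me3SiCl in CH2Cl2 at −20 °C should give the 6-hydroxyimino ketone F4, which is already at the oxidation level of the dione. Exchange of the oxime with aqueous glyoxylic acid releases dione 31, which tautomerises, so the fallback comes back to the route at 32.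

Step 7. Carbonylation at the hindered propargylic ether may stall or lose its branched selectivity. The fallback sets out from 9 and splits the transformation in two: Markovnikov hydroiodination (Me3SiCl, NaI, H2O, MeCN, 0 °C) should give the 2-iodoalkene F5, and alkoxycarbonylation of this vinyl iodide (CO 1 atm, Pd(OAc)2, PPh3, K2CO3, but-3-en-1-ol, DMF, 50 °C) comes back to the route at 11.

Further compounds
F1 | step 17 | difluoroboron chelate of 25 | F[B-]4(F)OC5=C(C(=O)OC=C5OCc6ccccc6)C(C/C=C([C@H]1Oc2cc(OCc3ccccc3)cc(OCc3ccccc3)c2C[C@H]1OCc1ccccc1)\CC#C[C@H]1Oc2cc(OCc3ccccc3)cc(OCc3ccccc3)c2C[C@H]1OC(=O)c1cc(OCc2ccccc2)c(OCc2ccccc2)c(OCc2ccccc2)c1)=[O+]4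
F2 | step 17 | difluoroboron chelate of 3-(benzyloxy)-4-hydroxy-1-ChG-8-ChF-6,9-dihydro-5H-benzo[7]annulen-5-one | F[B-]4(F)Oc5c(OCc6ccccc6)cc([C@H]1Oc2cc(OCc3ccccc3)cc(OCc3ccccc3)c2C[C@H]1OC(=O)c1cc(OCc2ccccc2)c(OCc2ccccc2)c(OCc2ccccc2)c1)c7c5C(=[O+]4)CC=C([C@H]1Oc2cc(OCc3ccccc3)cc(OCc3ccccc3)c2C[C@H]1OCc1ccccc1)C7
F3 | step 17 | 3-(benzyloxy)-4-hydroxy-1-ChG-8-ChF-6,9-dihydro-5H-benzo[7]annulen-5-one | Oc5c(OCc6ccccc6)cc([C@H]1Oc2cc(OCc3ccccc3)cc(OCc3ccccc3)c2C[C@H]1OC(=O)c1cc(OCc2ccccc2)c(OCc2ccccc2)c(OCc2ccccc2)c1)c7c5C(=O)CC=C([C@H]1Oc2cc(OCc3ccccc3)cc(OCc3ccccc3)c2C[C@H]1OCc1ccccc1)C7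
F4 | step 18 | 3,4-bis(benzyloxy)-6-(hydroxyimino)-1-ChG-8-ChF-6,9-dihydro-5H-benzo[7]annulen-5-one | O=C4C(=NO)C=C([C@H]1Oc2cc(OCc3ccccc3)cc(OCc3ccccc3)c2C[C@H]1OCc1ccccc1)Cc5c([C@H]1Oc2cc(OCc3ccccc3)cc(OCc3ccccc3)c2C[C@H]1OC(=O)c1cc(OCc2ccccc2)c(OCc2ccccc2)c(OCc2ccccc2)c1)cc(OCc6ccccc6)c(OCc6ccccc6)c54
F5 | step 7 | (2S,3R)-3,5,7-tris(benzyloxy)-2-(1-iodoethenyl)chromane (same spatial arrangement as 9) | C=C(I)[C@H]1Oc2cc(OCc3ccccc3)cc(OCc3ccccc3)c2C[C@H]1OCc1ccccc1
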